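**Retrosynthetic overview**
- The target is reached by hydrogenolysis of its tetrabenzyl ether; both benzene rings are bought with their oxygen pattern in place (5-hydroxyvanillin for ring A, 4-bromocatechol for ring B).
- Key disconnection: the bond between chain carbon C7 (benzylic CH2) and C1 of the catechol ring B. It is made while the C3–C7 bond of a cyclopentanol is broken, in a ring-opening arylation of 1-(2-arylethyl)cyclopentan-1-ol with 4-bromo-1,2-bis(benzyloxy)benzene (cerium ligand-to-metal charge transfer plus nickel catalysis).
- Enabling feature: the ketone carbon C3 and the benzylic carbon C7 are 1,5-related along C3–C4–C5–C6–C7. They can therefore be the two ends of one C–C bond of a five-membered carbocycle, with C3 as carbinol carbon and C4–C7 as ring CH2 groups. β-Scission of the derived alkoxy radical unveils the C3 ketone and a C7 radical in one event.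
- The cyclopentanol comes from a dihydrocinnamate ester and the 1,4-di-Grignard reagent of 1,4-dibromobutane; the ester comes from 5-hydroxyvanillin by benzylation, Wittig olefination and alkene hydrogenation.
- Ring order: the only ring formed is the temporary cyclopentane (step 4); it is opened again in step 6.

Key step: step 6

Remark: the target has no stereocentre and no stereogenic double bond, so no stereocontrol is needed. Locants C1–C7 refer to the heptane chain (C3 = ketone carbon, C7 = CH2 bound to ring B).

**Step 1**
Reactants: 1 3,4-dihydroxy-5-methoxybenzaldehyde (5-hydroxyvanillin); 2 benzyl bromide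
Product: 3 3,4-bis(benzyloxy)-5-methoxybenzaldehyde
Conditions: BnBr (2.4 equiv), K2CO3, DMF, 60 °C
Reagents that add atoms: benzyl bromide, BrCc1ccccc1
Why: Williamson ether synthesis, in which both phenoxides formed by K2CO3 should be alkylated by the benzylic bromide (SN2) while the aldehyde stays untouched.

**Step 2**
Reactants: 3 3,4-bis(benzyloxy)-5-methoxybenzaldehyde; 4 ethyl (triphenylphosphoranylidene)acetate
Product: 5 ethyl (E)-3-[3,4-bis(benzyloxy)-5-methoxyphenyl]prop-2-enoate
Conditions: Ph3P=CHCO2Et (1.2 equiv), PhMe, 80 °C
Reagents that add atoms: ethyl (triphenylphosphoranylidene)acetate, CCOC(=O)C=P(c1ccccc1)(c1ccccc1)c1ccccc1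
Why: Wittig olefination with a stabilised ylide, which should give the E-cinnamate (the alkene geometry is of no consequence, since the double bond is removed in step 3).

**Step 3**
Reactants: 5 ethyl (E)-3-[3,4-bis(benzyloxy)-5-methoxyphenyl]prop-2-enoate
Product: 6 ethyl 3-[3,4-bis(benzyloxy)-5-methoxyphenyl]propanoate
Conditions: H2 (3 atm), RhCl(PPh3)3 (5 mol %), PhMe/EtOH, 50 °C
Reagents that add atoms: none
Why: Homogeneous hydrogenation with Wilkinson's catalyst should saturate the disubstituted alkene without hydrogenolysis of the aryl benzyl ethers, which a heterogeneous palladium catalyst would put at risk.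

**Step 4**
Reactants: 6 ethyl 3-[3,4-bis(benzyloxy)-5-methoxyphenyl]propanoate; 7 1,4-dibromobutane
Product: 9 1-{2-[3,4-bis(benzyloxy)-5-methoxyphenyl]ethyl}cyclopentan-1-ol, via butane-1,4-diylbis(magnesium bromide) 8 (not isolated)
Conditions: 7 (1.5 equiv), Mg, THF, reflux; then 6, THF, 0 °C to rt; sat. aq NH4Cl
Reagents that add atoms: 1,4-dibromobutane, BrCCCCBr (delivered as its di-Grignard reagent)
Why: Annulating double Grignard addition, in which the first C–Mg bond converts the ester into a ketone carrying a δ-C–Mg bond that should close the cyclopentane by intramolecular 1,2-addition (5-exo-trig), the standard route from esters to 1-substituted cyclopentanols.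

**Step 5**
Reactants: 10 4-bromobenzene-1,2-diol (4-bromocatechol); 2 benzyl bromide
Product: 11 1,2-bis(benzyloxy)-4-bromobenzene
Conditions: BnBr (2.4 equiv), K2CO3, DMF, 60 °C
Reagents that add atoms: benzyl bromide, BrCc1ccccc1
Why: Williamson ether synthesis of both phenols, which also protects the catechol against oxidation in step 6.

**Step 6**
Reactants: 9 1-{2-[3,4-bis(benzyloxy)-5-methoxyphenyl]ethyl}cyclopentan-1-ol; 11 1,2-bis(benzyloxy)-4-bromobenzene
Product: 12 1-[3,4-bis(benzyloxy)-5-methoxyphenyl]-7-[3,4-bis(benzyloxy)phenyl]heptan-3-one
Conditions: CeCl3 (10 mol %), n-Bu4NCl (20 mol %), 9,10-diphenylanthracene (10 mol %), NiCl2·glyme (10 mol %), 4,4'-di-tert-butyl-2,2'-bipyridine (12 mol %), NaHCO3 (2 equiv), 11 (1.5 equiv), MeCN/PhCF3, 400 nm LEDs, rt, Ar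
Reagents that add atoms: none
Why: The tertiary alcohol of 9 should bind tetravalent cerium as an alkoxide, and 400 nm light should homolyse the Ce–O bond by ligand-to-metal charge transfer; the cyclopentyloxy radical then undergoes β-scission of a ring C–C bond, which unveils the C3 ketone and a primary C7 radical that is captured by the aryl nickel bromide from oxidative addition of 11 to zerovalent nickel, and reductive elimination from trivalent nickel forms the CH2–aryl bond, while photoexcited 9,10-diphenylanthracene returns nickel to the zerovalent state and its radical cation reoxidises trivalent cerium. The closest known reaction types are the cerium/nickel dual-catalytic dehydroxymethylative arylation of free aliphatic alcohols with aryl bromides, the cerium-photocatalysed ring opening of tertiary cyclopentanols, and the photoredox/nickel ring-opening arylation of tertiary cycloalkanols to remotely arylated ketones. No ring is closed (the temporary cyclopentane is opened) and no stereocentre is formed. The step needs endocyclic instead of exocyclic β-scission, which should be secured because the two ring bonds at the carbinol carbon are equivalent by symmetry and their cleavage releases cyclopentane strain, whereas loss of the 2-arylethyl group would give an equally unstabilised primary radical without that gain. It also needs radical capture by nickel to outrun hydrogen abstraction, which is helped by the absence of any C–H in a 1,5-relationship to the oxygen in the side chain and by 11 carrying the only carbon–halogen bond.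

**Step 7**
Reactants: 12 1-[3,4-bis(benzyloxy)-5-methoxyphenyl]-7-[3,4-bis(benzyloxy)phenyl]heptan-3-one
Product: 13 1-(3,4-dihydroxy-5-methoxyphenyl)-7-(3,4-dihydroxyphenyl)heptan-3-one
Conditions: H2 (1 atm), 10% Pd/C, EtOAc/EtOH, rt; filtration and concentration under Ar
Reagents that add atoms: none
Why: Hydrogenolysis of the four aryl benzyl ethers over palladium on carbon, under which an isolated dialkyl ketone and the aryl methyl ether should remain intact.

**Compound list**
1 | 3,4-dihydroxy-5-methoxybenzaldehyde (5-hydroxyvanillin) | COc1cc(C=O)cc(O)c1O | starting material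
2 | benzyl bromide | BrCc1ccccc1 | starting material
3 | 3,4-bis(benzyloxy)-5-methoxybenzaldehyde | COc1cc(C=O)cc(OCc2ccccc2)c1OCc1ccccc1 | intermediate
4 | ethyl (triphenylphosphoranylidene)acetate | CCOC(=O)C=P(c1ccccc1)(c1ccccc1)c1ccccc1 | starting material
5 | ethyl (E)-3-[3,4-bis(benzyloxy)-5-methoxyphenyl]prop-2-enoate | CCOC(=O)/C=C/c1cc(OC)c(OCc2ccccc2)c(OCc2ccccc2)c1 | intermediate
6 | ethyl 3-[3,4-bis(benzyloxy)-5-methoxyphenyl]propanoate | CCOC(=O)CCc1cc(OC)c(OCc2ccccc2)c(OCc2ccccc2)c1 | intermediate
7 | 1,4-dibromobutane | BrCCCCBr | starting material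
8 | butane-1,4-diylbis(magnesium bromide) | Br[Mg]CCCC[Mg]Br | intermediate
9 | 1-{2-[3,4-bis(benzyloxy)-5-methoxyphenyl]ethyl}cyclopentan-1-ol | COc1cc(CCC2(O)CCCC2)cc(OCc2ccccc2)c1OCc1ccccc1 | intermediate
10 | 4-bromobenzene-1,2-diol (4-bromocatechol) | Oc1ccc(Br)cc1O | starting material
11 | 1,2-bis(benzyloxy)-4-bromobenzene | Brc1ccc(OCc2ccccc2)c(OCc2ccccc2)c1 | intermediate
12 | 1-[3,4-bis(benzyloxy)-5-methoxyphenyl]-7-[3,4-bis(benzyloxy)phenyl]heptan-3-one | COc1cc(CCC(=O)CCCCc2ccc(OCc3ccccc3)c(OCc3ccccc3)c2)cc(OCc2ccccc2)c1OCc1ccccc1 | intermediate
13 | 1-(3,4-dihydroxy-5-methoxyphenyl)-7-(3,4-dihydroxyphenyl)heptan-3-one | COc1cc(CCC(=O)CCCCc2ccc(O)c(O)c2)cc(O)c1O | target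

**Total step count:** 7
**Longest linear sequence:** 6 steps (steps 1, 2, 3, 4, 6 and 7, from 5-hydroxyvanillin)

**Steps most likely to fail**

Step 6. Oxidative addition of the electron-rich aryl bromide to nickel may be slow, so that the ring-opened radical is lost by hydrogen abstraction or dimerisation; hydrogen abstraction at the benzylic ether CH2 groups may also compete with alkoxy radical formation. The fallback abandons the radical ring opening for a polar chain assembly; it sets out from 11, uses aldehyde 3 as partner and comes back to the route at 13. Sonogashira coupling of 11 with commercial hex-5-yn-2-one (PdCl2(PPh3)2, CuI, Et3N, 60 °C) should give 6-[3,4-bis(benzyloxy)phenyl]hex-5-yn-2-one F1, in which the same aryl–carbon bond is already in place. Claisen–Schmidt condensation of the methyl group of F1 with 3 (pyrrolidine, AcOH, THF, rt) should give (E)-1-[3,4-bis(benzyloxy)-5-methoxyphenyl]-7-[3,4-bis(benzyloxy)phenyl]hept-1-en-6-yn-3-one F2. Hydrogenation of F2 (H2, Pd/C, EtOAc/EtOH) should saturate the alkene and the alkyne and remove the four benzyl groups in one operation to give 13.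

Step 4. Enolisation of the ester or of the intermediate ketone by the basic di-Grignard reagent, or intermolecular addition in place of ring closure, may lower the yield of the annulation. The fallback builds the ring by metathesis; it sets out from 6 and comes back at 9. Double addition of allylmagnesium bromide to 6 (THF, 0 °C) should give 4-{2-[3,4-bis(benzyloxy)-5-methoxyphenyl]ethyl}hepta-1,6-dien-4-ol F3. Ring-closing metathesis with the second-generation Grubbs catalyst (CH2Cl2, 40 °C) should give 1-{2-[3,4-bis(benzyloxy)-5-methoxyphenyl]ethyl}cyclopent-3-en-1-ol F4. Hydrogenation of the ring alkene with RhCl(PPh3)3 and H2, which spares the benzyl ethers, should give 9.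

Step 7. Cleavage of the four ethers may stop short, the ketone may be over-reduced on prolonged exposure, and the liberated catechols may oxidise in air during isolation. The fallback replaces reductive cleavage by Lewis-acid cleavage with a cation scavenger; it sets out from 12 and comes back at 13. Treatment of 12 with BCl3 and pentamethylbenzene (CH2Cl2, −78 °C) should remove the benzyl groups as benzylpentamethylbenzene while the aryl methyl ether and the ketone survive at this temperature; this fallback makes no new compound (F0).

**Further compounds**
F1 | step 6 | 6-[3,4-bis(benzyloxy)phenyl]hex-5-yn-2-one | CC(=O)CCC#Cc1ccc(OCc2ccccc2)c(OCc2ccccc2)c1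
F2 | step 6 | (E)-1-[3,4-bis(benzyloxy)-5-methoxyphenyl]-7-[3,4-bis(benzyloxy)phenyl]hept-1-en-6-yn-3-one | COc1cc(/C=C/C(=O)CCC#Cc2ccc(OCc3ccccc3)c(OCc3ccccc3)c2)cc(OCc2ccccc2)c1OCc1ccccc1
F3 | step 4 | 4-{2-[3,4-bis(benzyloxy)-5-methoxyphenyl]ethyl}hepta-1,6-dien-4-ol | C=CCC(O)(CC=C)CCc1cc(OC)c(OCc2ccccc2)c(OCc2ccccc2)c1
F4 | step 4 | 1-{2-[3,4-bis(benzyloxy)-5-methoxyphenyl]ethyl}cyclopent-3-en-1-ol | OC1(CCc2cc(OC)c(OCc3ccccc3)c(OCc3ccccc3)c2)CC=CC1
F0 | step 7 | none | none
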